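**Retrosynthetic overview**
1. C8–Cl / C7–OH: HCl opens a 7α,8α-epoxide at the allylic C8 with inversion. The 5,6-acetonide is hydrolysed in the same flask.
2. The epoxide lies on the acetonide face. It is therefore made from the 7,8-alkene through a bromohydrin (bromonium on the open face), not by direct epoxidation.
3. Key disconnection: C4a is cut out of the carbocycle. The six-membered ring is a (4R,5R)-4,5-dioxygenated cyclopent-2-enone enlarged by one carbon, the diazo carbon of an alkynyl diazomethyl ketone (1,2-shift of C5 from C8a to C4a). O1–C2 then closes 6-endo onto the ynone.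
4. The diazo ynone comes from a catechol-derived benzyl bromide, the C3 dianion of propyne and an acetyl unit, followed by diazo transfer.
5. Ring order: arene (bought) → five-membered carbocycle (bought, carries C5/C6) → six-membered carbocycle (ring expansion) → γ-pyrone (same flask) → oxirane (made and opened).

Assumption: enone 12 (the D-ribose-derived acetonide of (4R,5R)-4,5-dihydroxycyclopent-2-enone) and propyne are bought; chromone numbering (O1, C2–C4, C4a, C5–C8, C8a) is used for 13–19, and α means the face that carries the C5/C6 oxygens.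

**Step 1**
Reactants: 1 catechol (benzene-1,2-diol)
Product: 3 2-methoxyphenyl pivalate, via guaiacol 2 (not isolated)
Conditions: MeI (1.0 equiv), K2CO3 (2.5 equiv), acetone, reflux; then PivCl (1.1 equiv), rt
Reagents that add atoms: iodomethane CI; pivaloyl chloride CC(C)(C)C(=O)Cl
Why: Williamson mono-O-methylation followed in the same pot by O-acylation of the remaining phenol; the pivalate (no α-H, hindered) makes this oxygen the weaker donor for step 2 and masks the phenol until step 6, and veratrole and catechol dipivalate are removed by chromatography.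

**Step 2**
Reactants: 3 2-methoxyphenyl pivalate
Product: 4 5-(bromomethyl)-2-methoxyphenyl pivalate
Conditions: (CH2O)n, 33% HBr/AcOH, 25–40 °C
Reagents that add atoms: formaldehyde (from paraformaldehyde) C=O; hydrogen bromide Br
Why: Blanc-type bromomethylation (electrophilic aromatic substitution) attacks the free position para to the methoxy group, the strongest donor on the ring, and gives the 3-oxy-4-methoxybenzyl pattern.

**Step 3**
Reactants: 4 5-(bromomethyl)-2-methoxyphenyl pivalate; 5 propyne; 6 N-methoxy-N-methylacetamide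
Product: 9 2-methoxy-5-(5-oxohex-3-yn-1-yl)phenyl pivalate, via 1,3-dilithiopropyne 7 (not isolated), via lithium acetylide 8 (not isolated)
Conditions: 5, n-BuLi (2.0 equiv), TMEDA, Et2O–hexane, −78 to 0 °C; 4 (1.0 equiv), THF, −78 °C; 6, −78 to −20 °C; AcOH quench
Reagents that add atoms: n-butyllithium [Li]CCCC (lithium in 7 and 8 only)
Why: The dianion is alkylated at its more reactive sp3 terminus (SN2 on the activated benzylic bromide, faster at −78 °C than attack on the hindered ester), and the remaining acetylide is acylated once by the Weinreb amide (Weinreb ketone synthesis).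

**Step 4**
Reactants: 9 2-methoxy-5-(5-oxohex-3-yn-1-yl)phenyl pivalate
Product: 11 5-(6-diazo-5-oxohex-3-yn-1-yl)-2-methoxyphenyl pivalate, via trifluoroacetyl ketone 10 (not isolated)
Conditions: LiHMDS (1.1 equiv), THF, −78 °C; CF3CO2CH2CF3 (1.2 equiv); 5% HCl wash; crude, MsN3 (1.5 equiv), Et3N, H2O (1 equiv), MeCN, 0 °C to rt
Reagents that add atoms: methanesulfonyl azide CS(=O)(=O)N=[N+]=[N-]; 2,2,2-trifluoroethyl trifluoroacetate O=C(OCC(F)(F)F)C(F)(F)F (CF3CO in 10 only)
Why: Danheiser detrifluoroacetylative diazo transfer (Regitz type): the kinetic methyl enolate is trifluoroacetylated, the activated CH2 takes N2 from the azide and loses CF3CO, a method designed for conjugated methyl ketones whose diazo ketones cannot be made from diazomethane.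

**Step 5**
Reactants: 11 5-(6-diazo-5-oxohex-3-yn-1-yl)-2-methoxyphenyl pivalate; 12 (4R,5R)-4,5-(isopropylidenedioxy)cyclopent-2-en-1-one
Product: 14 2-methoxy-5-{2-[(5S,6R)-5,6-(isopropylidenedioxy)-4-oxo-5,6-dihydro-4H-chromen-2-yl]ethyl}phenyl pivalate, via alkynoyl enone 13 (not isolated)
Conditions: Sc(OTf)3 (10 mol %), 4 Å MS, CH2Cl2, −40 to 0 °C, slow addition of 11 to 12 (1.2 equiv); then Et3N (20 mol %), rt
Reagents that add atoms: none
Why: Proposed new method: a Tiffeneau–Demjanov/Büchner–Curtius–Schlotterbeck-type one-carbon ring expansion in which the diazo carbon of an alkynyl diazomethyl ketone adds to the Sc(III)-activated C=O of 12 and the β-oxido diazonium loses N2 with 1,2-shift of the saturated, oxygen-bearing α′-carbon (future C5, migrating with retention, so C5 and C6 are carried over unchanged) rather than of the vinyl carbon (its shift would break the enone conjugation, and the α-oxygen lone pair stabilises the migrating centre), giving 2-alkynoyl enone 13, whose enol closes 6-endo-dig onto the ynone to the γ-pyrone; the closest known reactions are the Lewis-acid-promoted homologation of cycloalkenones with ethyl diazoacetate (insertion on the saturated side), Sc(III)-catalysed ketone/diazo ester homologation and the amine-catalysed closure of o-hydroxyaryl ynones to chromones, and what is new is the diazo ynone partner, the α′-alkoxy enone substrate and the merging of both events into one pyranone annulation.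

**Step 6**
Reactants: 14 2-methoxy-5-{2-[(5S,6R)-5,6-(isopropylidenedioxy)-4-oxo-5,6-dihydro-4H-chromen-2-yl]ethyl}phenyl pivalate
Product: 17 (5S,6S,7S,8S)-7,8-epoxy-2-[2-(3-hydroxy-4-methoxyphenyl)ethyl]-5,6-(isopropylidenedioxy)-5,6,7,8-tetrahydro-4H-chromen-4-one, via bromohydrin 15 (not isolated), via epoxy pivalate 16 (not isolated)
Conditions: NBS (1.05 equiv), THF–H2O 4:1, 0 °C, dark; crude, K2CO3 (3 equiv), MeOH, 0 °C to rt
Reagents that add atoms: water O; N-bromosuccinimide O=C1CCC(=O)N1Br (bromine in 15 only)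
Why: Bromohydrin formation followed by intramolecular Williamson closure: the bromonium forms on the face anti to the acetonide, water opens it anti, and SN2 closure puts the oxirane on the α face and sets C7 and C8 (either bromohydrin regioisomer gives the same epoxide); carbonate/methanol then transesterifies the aryl pivalate.

**Step 7**
Reactants: 17 (5S,6S,7S,8S)-7,8-epoxy-2-[2-(3-hydroxy-4-methoxyphenyl)ethyl]-5,6-(isopropylidenedioxy)-5,6,7,8-tetrahydro-4H-chromen-4-one
Product: 19 (5S,6S,7S,8R)-8-chloro-5,6,7-trihydroxy-2-[2-(3-hydroxy-4-methoxyphenyl)ethyl]-5,6,7,8-tetrahydro-4H-chromen-4-one, via chlorohydrin acetonide 18 (not isolated)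
Conditions: HCl (4 M in dioxane, 3 equiv), THF, −10 °C; then H2O, rt
Reagents that add atoms: hydrogen chloride Cl
Why: Acid-promoted SN2 opening of a γ,δ-epoxy enone-type oxirane: chloride attacks the allylic C8 from the β face with inversion (trans-diaxial, Fürst–Plattner) while C7 keeps its α C–O bond, giving 8β-Cl/7α-OH, and the added water then hydrolyses the acetonide without touching C5 and C6.

**Compound list**
1 | catechol | Oc1ccccc1O | starting material
2 | guaiacol (2-methoxyphenol) | COc1ccccc1O | intermediate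
3 | 2-methoxyphenyl pivalate | COc1ccccc1OC(=O)C(C)(C)C | intermediate
4 | 5-(bromomethyl)-2-methoxyphenyl pivalate | COc1ccc(CBr)cc1OC(=O)C(C)(C)C | intermediate
5 | propyne | CC#C | starting material
6 | N-methoxy-N-methylacetamide | CC(=O)N(C)OC | starting material
7 | 1,3-dilithiopropyne | [Li]CC#C[Li] | intermediate
8 | lithium 4-[4-methoxy-3-(pivaloyloxy)phenyl]but-1-yn-1-ide | [Li]C#CCCc1ccc(OC)c(OC(=O)C(C)(C)C)c1 | intermediate
9 | 2-methoxy-5-(5-oxohex-3-yn-1-yl)phenyl pivalate | CC(=O)C#CCCc1ccc(OC)c(OC(=O)C(C)(C)C)c1 | intermediate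
10 | 2-methoxy-5-(8,8,8-trifluoro-5,7-dioxooct-3-yn-1-yl)phenyl pivalate | O=C(CC(=O)C(F)(F)F)C#CCCc1ccc(OC)c(OC(=O)C(C)(C)C)c1 | intermediate
11 | 5-(6-diazo-5-oxohex-3-yn-1-yl)-2-methoxyphenyl pivalate | [N-]=[N+]=CC(=O)C#CCCc1ccc(OC)c(OC(=O)C(C)(C)C)c1 | intermediate
12 | (4R,5R)-4,5-(isopropylidenedioxy)cyclopent-2-en-1-one = (3aR,6aR)-2,2-dimethyl-3a,6a-dihydro-4H-cyclopenta[d][1,3]dioxol-4-one | O=C1C=C[C@H]2OC(C)(C)O[C@@H]12 | starting material
13 | (4R,5S)-4,5-(isopropylidenedioxy)-6-{5-[4-methoxy-3-(pivaloyloxy)phenyl]pent-2-ynoyl}cyclohex-2-en-1-one (C6 enolised/epimeric) | O=C1C=C[C@H]2OC(C)(C)O[C@H]2C1C(=O)C#CCCc1ccc(OC)c(OC(=O)C(C)(C)C)c1 | intermediate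
14 | 2-methoxy-5-{2-[(5S,6R)-5,6-(isopropylidenedioxy)-4-oxo-5,6-dihydro-4H-chromen-2-yl]ethyl}phenyl pivalate | COc1ccc(CCc2cc(=O)c3c(o2)C=C[C@H]4OC(C)(C)O[C@@H]34)cc1OC(=O)C(C)(C)C | intermediate
15 | (5S,6S,7S,8R)-7-bromo-8-hydroxy-5,6-(isopropylidenedioxy) tetrahydrochromone, aryl pivalate (8-OH α, 7-Br β) | COc1ccc(CCc2cc(=O)c3c(o2)[C@@H](O)[C@H](Br)[C@H]4OC(C)(C)O[C@@H]34)cc1OC(=O)C(C)(C)C | intermediate
16 | (5S,6S,7S,8S)-7,8-epoxy-5,6-(isopropylidenedioxy) tetrahydrochromone, aryl pivalate (oxirane and dioxolane both α) | COc1ccc(CCc2cc(=O)c3c(o2)[C@H]5O[C@H]5[C@H]4OC(C)(C)O[C@@H]34)cc1OC(=O)C(C)(C)C | intermediate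
17 | (5S,6S,7S,8S)-7,8-epoxy-2-[2-(3-hydroxy-4-methoxyphenyl)ethyl]-5,6-(isopropylidenedioxy)-5,6,7,8-tetrahydro-4H-chromen-4-one | COc1ccc(CCc2cc(=O)c3c(o2)[C@H]5O[C@H]5[C@H]4OC(C)(C)O[C@@H]34)cc1O | intermediate
18 | (5S,6R,7S,8R)-8-chloro-7-hydroxy-2-[2-(3-hydroxy-4-methoxyphenyl)ethyl]-5,6-(isopropylidenedioxy)-5,6,7,8-tetrahydro-4H-chromen-4-one | COc1ccc(CCc2cc(=O)c3c(o2)[C@H](Cl)[C@@H](O)[C@H]4OC(C)(C)O[C@@H]34)cc1O | intermediate
19 | (5S,6S,7S,8R)-8-chloro-5,6,7-trihydroxy-2-[2-(3-hydroxy-4-methoxyphenyl)ethyl]-5,6,7,8-tetrahydro-4H-chromen-4-one (CNP0362174.1) | COc1ccc(CCc2cc(=O)c3c(o2)[C@H](Cl)[C@@H](O)[C@@H](O)[C@H]3O)cc1O | target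

**Total steps:** 7. **Longest linear sequence:** 7 (1 → 3 → 4 → 9 → 11 → 14 → 17 → 19).

**Steps most likely to fail**

Step 5 (the new step).
- Risks: the vinyl carbon may migrate instead of C5, which would give the 7,8-acetonide regioisomer. The betaine may collapse to a spiro-epoxide. Compound 11 may consume itself by dipolar cycloaddition. Compound 13 may lose the C5 oxygen and aromatise before it cyclises.
- Fallback (known reactions only): it sets out from 12 and from acetylide 8 and comes back at 13, with ring enlargement and acylation done separately. Enone 12 is homologated with trimethylsilyldiazomethane and catalytic Sc(OTf)3, a known ketone homologation that ends, after a 1,3-Brook shift, in the silyl dienol ether F1. Acetylide 8 is quenched with CO2 and acidified to the alkynoic acid F2, which oxalyl chloride converts into the acid chloride F3. ZnCl2-catalysed C-acylation of the enol silane with F3 gives 13, which is closed to 14 with Et3N as before.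

Step 6.
- Risks: NBS may brominate the anisole ring or C3 of the pyranone faster than the deactivated 7,8-alkene. Methanolysis of the pivalate may be slow enough for methoxide to attack the epoxide.
- Fallback: it sets out from 14 and comes back at 19, replacing steric control by hydroxyl direction. The acetonide of 14 is hydrolysed first (80% AcOH, rt) to the cis-diol F4. Its allylic 6-OH steers a VO(acac)2/t-BuOOH epoxidation to the α face and gives the epoxy diol F5. K2CO3/MeOH frees the phenol to give the epoxy diol phenol F6, and anhydrous HCl as in step 7 gives 19 directly.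

Step 3.
- Risks: the dianion or the acetylide may attack the aryl pivalate. The heterogeneous dianion is also difficult to dose at one equivalent.
- Fallback: it sets out from 4 and comes back at 9, using a monoanion and an electrophilic acylation. 1-(Trimethylsilyl)propyne is deprotonated with one equivalent of n-BuLi to 3-lithio-1-(trimethylsilyl)propyne F7, which is alkylated with 4 to the silyl alkyne F8. The C–Si bond is then acylated with acetyl chloride to give 9 (AlCl3, CH2Cl2, −20 °C, ipso-acylation of an alkynylsilane; CuCl in DMI is the non-acidic variant).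

**Further compounds**
F1 | step 5 | silyl dienol ether, (5R,6S)-5,6-(isopropylidenedioxy)-2-(trimethylsilyloxy)cyclohexa-1,3-diene | C[Si](C)(C)OC1=C[C@@H]2OC(C)(C)O[C@@H]2C=C1
F2 | step 5 | alkynoic acid, 5-[4-methoxy-3-(pivaloyloxy)phenyl]pent-2-ynoic acid | OC(=O)C#CCCc1ccc(OC)c(OC(=O)C(C)(C)C)c1
F3 | step 5 | acid chloride, 5-[4-methoxy-3-(pivaloyloxy)phenyl]pent-2-ynoyl chloride | ClC(=O)C#CCCc1ccc(OC)c(OC(=O)C(C)(C)C)c1
F4 | step 6 | cis-diol, (5S,6R)-5,6-dihydroxy-5,6-dihydrochromone aryl pivalate | COc1ccc(CCc2cc(=O)c3c(o2)C=C[C@@H](O)[C@H]3O)cc1OC(=O)C(C)(C)C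
F5 | step 6 | epoxy diol, (5S,6S,7S,8S)-7,8-epoxy-5,6-dihydroxy tetrahydrochromone aryl pivalate | COc1ccc(CCc2cc(=O)c3c(o2)[C@H]4O[C@H]4[C@@H](O)[C@H]3O)cc1OC(=O)C(C)(C)C
F6 | step 6 | epoxy diol phenol, (5S,6S,7S,8S)-7,8-epoxy-5,6-dihydroxy-2-[2-(3-hydroxy-4-methoxyphenyl)ethyl]-5,6,7,8-tetrahydro-4H-chromen-4-one | COc1ccc(CCc2cc(=O)c3c(o2)[C@H]4O[C@H]4[C@@H](O)[C@H]3O)cc1O
F7 | step 3 | 3-lithio-1-(trimethylsilyl)propyne | [Li]CC#C[Si](C)(C)C
F8 | step 3 | silyl alkyne, 2-methoxy-5-[4-(trimethylsilyl)but-3-yn-1-yl]phenyl pivalate | C[Si](C)(C)C#CCCc1ccc(OC)c(OC(=O)C(C)(C)C)c1
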